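Readings and results were computed for an exercise; scatter was added.

A peak that is small but still shrinking is easily read as a flask in motion, so before judging the ochre flask we must say how much of its charge can still move.

all flasks: starting material 0.20 M
- ochre: reagent 0.80 M; protic impurity 4 mM; the very flask that is asked about, followed so far
- flask: reagent 0.800 M; protic impurity 4.00 mM; time 2.0 d

- ochre (time / h: starting material / %, target / %): 2.00: 44.6, 12.3; 5.00: 23.0, 33.1; 10.0: 8.4, 44.0; 15.0: 4.8, 48.2

(each reading ± 1 percentage point)

- a species is counted by the starting material in it: one side product B counts as two
- the numbers in the tables scatter with a standard deviation of 1 percentage point
- steps under discussion: starting material + reagent <-> intermediate A; starting material + reagent -> side product A; intermediate A -> intermediate B; reagent + intermediate B -> target; starting material + target -> side product B; starting material + protic impurity -> quenched substrate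
- the reaction counts as stopped when no species that holds the starting material changes by six tenths of a point or more over the second half of the time

- which holds at 2.0 d: what has brought the reaction to rest, or that it has not come to rest (the reagent has run out first / forward and back rates have come level / it is still moving / all of the starting material has reacted)
- conversion of starting material at 2.0 d
- amount of target at 2.0 d, in percent of the starting material charged

1. The stop rule looks at the second half of the time, from 24.0 h on, and whatever changes then comes out of what has not yet reached an end product. Side product B, counted double, can move by up to twice its share. So our sign of rest is that this remainder stands, when the second half begins, under half of the stop mark of 0.600% of the charge, that is under 0.300%, where even the double count stays below the mark. A remainder above the mark that is starting material and keeps falling moves its own peak past the mark, and between the two marks this test gives no verdict.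

2. With the reagent charged at 4.00 equivalents, we treat the tail of the ochre run as pseudo-first-order, with one decay constant for the fraction left. Starting material falls from 23.0% at 5.00 h to 4.8% at 15.0 h, which gives 0.157 h⁻¹.

3. The intermediates are not in the readings, so we let starting material stand for them. Carrying the last reading forward, we get the reservoir at half time, the fraction of the charge still in starting material, intermediate A or intermediate B at half the asked time: 1.17%. That is 1.95 times the mark, so we say the ochre flask is still moving, though the last reading scatters by 1 percentage point, which makes this margin soft.

4. The forecast also says it is still moving, in its words “narrowly still moving, though nearly finished”, with conversion 99.7% and target 51.5%.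

5. The ochre flask gives: all of the starting material has reacted, with conversion >99.9% and target 49.5%.

    starting material + reagent ⇌ intermediate A (K = 1.30 M⁻¹, k = 0.0132 M⁻¹ min⁻¹)
    starting material + reagent → side product A (k = 0.00190 M⁻¹ min⁻¹)
    intermediate A → intermediate B (k = 0.00617 min⁻¹)
    reagent + intermediate B → target (k = 0.0834 M⁻¹ min⁻¹)
    starting material + target → side product B (k = 0.0146 M⁻¹ min⁻¹)
    starting material + protic impurity → quenched substrate (k = 2.85 M⁻¹ min⁻¹)

6. The reservoir of the ochre flask at 1.00 d is 0.576%, less than our 1.17%, and it lies above 0.300% and just under the mark of 0.600%, so the test gives no verdict on the ochre flask, whose starting material stands at 0.357% at that time and at 0% at 2.0 d. Ten times the asked time, 20.0 d, changes the target by nothing. The flask with 0.32 M of reagent fails the test, since at the asked time, 2.00 d, it already holds a reservoir of 2.13%, above the mark, of which 1.85% is starting material.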